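**Retrosynthetic overview**

1. Target acid ⇐ its allyl ester, by deallylation with zerovalent palladium at room temperature as the last step, so the finished stereocentre never sees heat or light.
2. The pyran ring is the only ring made, and it is made second to last. It comes from a plastoquinone-type prenylquinone by tautomerisation to the hydroxy-o-quinone methide and oxa-6π electrocyclisation, the presumed biosynthetic route to chromenols. A chiral bifunctional amine is used so that the ring closure itself sets C2 as S.
3. Quinone ⇐ 2,3-dimethylhydroquinone (aromatic ring bought) + a C20 allylic alcohol, by Friedel–Crafts prenyl transfer and Ag2O oxidation.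
4. C20 allylic alcohol ⇐ E-selective Wittig reaction of a C12 hydroxy aldehyde with an α-homoprenyl ester ylide; this sets the 2E acid alkene.
5. C12 aldehyde ⇐ (E,E)-farnesyl acetate (terminal bromohydrin, epoxide, H5IO6 cleavage); ylide ⇐ allyl (triphenylphosphoranylidene)acetate + 5-bromo-2-methylpent-2-ene.

Assumption: the sense of induction of the new step 6 cannot be predicted; the catalyst pseudo-enantiomer (quinidine- or quinine-derived) that gives (2S) is assigned from the first run.

The target is (2E,6E)-9-[(2S)-6-hydroxy-2,7,8-trimethyl-2H-chromen-2-yl]-6-methyl-2-(4-methylpent-3-en-1-yl)nona-2,6-dienoic acid. The ester group is trans to the main chain across the 2,3-alkene, which is the geometry an E-selective Wittig reaction delivers.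

**Route**

Step 1
Reactants: 1 allyl (triphenylphosphoranylidene)acetate; 2 5-bromo-2-methylpent-2-ene
Product: 4 allyl 6-methyl-2-(triphenyl-λ5-phosphanylidene)hept-5-enoate, via phosphonium bromide 3 (not isolated)
Conditions: NaI (10 mol%), MeCN, 80 °C, 36 h; then 2 M NaOH, CH2Cl2/H2O, 0 °C
Reagents that add atoms: none
Why: C-alkylation of the ester-stabilised ylide by the primary bromide (SN2, helped by catalytic iodide exchange) gives the phosphonium salt, and aqueous NaOH removes its remaining α-hydrogen to give the α-substituted stabilised ylide (ylide alkylation).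

Step 2
Reactants: 5 (2E,6E)-3,7,11-trimethyldodeca-2,6,10-trien-1-yl acetate [(E,E)-farnesyl acetate]
Product: 7 (2E,6E)-9-(3,3-dimethyloxiran-2-yl)-3,7-dimethylnona-2,6-dien-1-ol (racemic 10,11-epoxyfarnesol), via bromohydrin acetate 6 (not isolated)
Conditions: N-bromosuccinimide (1.1 equiv), THF/H2O (5:2), 0 °C; then K2CO3, MeOH, 20 °C
Reagents that add atoms: water, O (becomes the epoxide oxygen); N-bromosuccinimide, O=C1CCC(=O)N1Br (its bromine is carried only in 6 and is lost on epoxide closure)
Why: van Tamelen terminal functionalisation, in which the coiled polyene in aqueous THF exposes only the terminal trisubstituted alkene to bromonium formation (the 2,3-alkene is also deactivated by the allylic acetate), water opens it at the tertiary carbon, and K2CO3/MeOH closes the bromohydrin to the epoxide and methanolyses the acetate; the racemic epoxide carbon is destroyed in step 3.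

Step 3
Reactants: 7 (2E,6E)-9-(3,3-dimethyloxiran-2-yl)-3,7-dimethylnona-2,6-dien-1-ol
Product: 8 (4E,8E)-10-hydroxy-4,8-dimethyldeca-4,8-dienal
Conditions: H5IO6 (1.2 equiv), THF/Et2O, 0 °C, 30 min
Reagents that add atoms: none
Why: periodic acid hydrolyses the trisubstituted epoxide to the vicinal diol and cleaves it in the same flask (Malaprade glycol cleavage) to the aldehyde and acetone, leaving the trisubstituted alkenes and the primary allylic alcohol untouched.

Step 4
Reactants: 8 (4E,8E)-10-hydroxy-4,8-dimethyldeca-4,8-dienal; 4 allyl 6-methyl-2-(triphenyl-λ5-phosphanylidene)hept-5-enoate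
Product: 9 allyl (2E,6E,10E)-12-hydroxy-6,10-dimethyl-2-(4-methylpent-3-en-1-yl)dodeca-2,6,10-trienoate
Conditions: 4 (1.3 equiv), toluene, 80 °C, 16 h
Reagents that add atoms: none
Why: Wittig olefination of an unhindered aliphatic aldehyde with an α-alkyl ester-stabilised ylide gives the trisubstituted enoate with the ester trans to the chain (2E, typically above 95:5) and tolerates the free alcohol.

Step 5
Reactants: 9 allyl (2E,6E,10E)-12-hydroxy-6,10-dimethyl-2-(4-methylpent-3-en-1-yl)dodeca-2,6,10-trienoate; 10 2,3-dimethylbenzene-1,4-diol (2,3-dimethylhydroquinone)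
Product: 12 allyl (2E,6E,10E)-12-(4,5-dimethyl-3,6-dioxocyclohexa-1,4-dien-1-yl)-6,10-dimethyl-2-(4-methylpent-3-en-1-yl)dodeca-2,6,10-trienoate, via hydroquinone 11 (not isolated)
Conditions: 10 (4 equiv), BF3·OEt2 (0.5 equiv), 1,4-dioxane, 20 °C, N2; aqueous wash; then Ag2O, MgSO4, Et2O, 20 °C; chromatography on AgNO3-impregnated SiO2 to remove the minor 10Z isomer (about 10%)
Reagents that add atoms: none
Why: Friedel–Crafts allylation of the electron-rich hydroquinone by the BF3-ionised allylic alcohol at its primary terminus (the two free ring positions are equivalent and excess arene suppresses dialkylation), the laboratory counterpart of aromatic prenyl transfer and the standard entry to plastoquinones, followed by Ag2O oxidation of the air-sensitive hydroquinone to the stable quinone.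

Step 6
Reactants: 12 allyl (2E,6E,10E)-12-(4,5-dimethyl-3,6-dioxocyclohexa-1,4-dien-1-yl)-6,10-dimethyl-2-(4-methylpent-3-en-1-yl)dodeca-2,6,10-trienoate
Product: 14 allyl (2E,6E)-9-[(2S)-6-hydroxy-2,7,8-trimethyl-2H-chromen-2-yl]-6-methyl-2-(4-methylpent-3-en-1-yl)nona-2,6-dienoate, via hydroxy-o-quinone methide 13 (not isolated)
Conditions: N-[3,5-bis(trifluoromethyl)phenyl]squaramide of 9-amino-9-deoxy-epi-quinidine or 9-amino-9-deoxy-epi-quinine (C32H28F6N4O3, 10 mol%; the pseudo-enantiomer that leads to the 2S series), CH2Cl2/toluene (1:1), 4 Å molecular sieves, 0 → 20 °C, argon, dark, 24–48 h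
Reagents that add atoms: none
Why: Proposed new method: amines such as Et3N or pyridine are known to isomerise prenylquinones to racemic chromenols by removing a C12–H (allylic and vinylogously α to the C3' carbonyl), reprotonating on oxygen and letting the hydroxy-o-quinone methide close by thermal disrotatory oxa-6π electrocyclisation; here the quinuclidine nitrogen of the catalyst is meant to do the same proton shuttle while the squaramide N–H pair is hydrogen-bonded to the C6' carbonyl oxygen that becomes O1, so that 13 is formed already docked in the chiral pocket and the catalyst selects one helical sense of the oxatriene, which together with the 10E geometry of 12 defines C2 as S, the uncatalysed racemic path being negligible because 12 is inert without base at 20 °C; the closest known reaction types are the amine-promoted quinone-to-chromenol isomerisation, chiral-cation-directed asymmetric 6π electrocyclisations of anions, and chiral Brønsted acid controlled closures of o-quinone-methide-type ion pairs to 2H-chromenes.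

Step 7
Reactants: 14 allyl (2E,6E)-9-[(2S)-6-hydroxy-2,7,8-trimethyl-2H-chromen-2-yl]-6-methyl-2-(4-methylpent-3-en-1-yl)nona-2,6-dienoate
Product: 15 (2E,6E)-9-[(2S)-6-hydroxy-2,7,8-trimethyl-2H-chromen-2-yl]-6-methyl-2-(4-methylpent-3-en-1-yl)nona-2,6-dienoic acid
Conditions: Pd(PPh3)4 (5 mol%), morpholine (5 equiv), THF, 20 °C, argon, dark; dilute citric acid work-up
Reagents that add atoms: none
Why: Tsuji–Trost deallylation, in which zerovalent palladium ionises only the allyl ester to a π-allyl complex that morpholine captures at room temperature and neutral pH, so the C2 stereocentre (labile only to heat or light through retro-6π ring opening), the free phenol and all alkenes are left as they are.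

**Compound list**

1 | allyl (triphenylphosphoranylidene)acetate | C=CCOC(=O)C=P(c1ccccc1)(c1ccccc1)c1ccccc1 | starting material
2 | 5-bromo-2-methylpent-2-ene | CC(C)=CCCBr | starting material
3 | [1-(allyloxycarbonyl)-5-methylhex-4-en-1-yl]triphenylphosphonium bromide (racemic) | C=CCOC(=O)C(CCC=C(C)C)[P+](c1ccccc1)(c1ccccc1)c1ccccc1.[Br-] | intermediate
4 | allyl 6-methyl-2-(triphenyl-λ5-phosphanylidene)hept-5-enoate | C=CCOC(=O)C(CCC=C(C)C)=P(c1ccccc1)(c1ccccc1)c1ccccc1 | intermediate
5 | (2E,6E)-3,7,11-trimethyldodeca-2,6,10-trien-1-yl acetate | CC(C)=CCC/C(C)=C/CC/C(C)=C/COC(C)=O | starting material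
6 | (2E,6E)-10-bromo-11-hydroxy-3,7,11-trimethyldodeca-2,6-dien-1-yl acetate (racemic) | CC(C)(O)C(Br)CC/C(C)=C/CC/C(C)=C/COC(C)=O | intermediate
7 | (2E,6E)-9-(3,3-dimethyloxiran-2-yl)-3,7-dimethylnona-2,6-dien-1-ol (racemic) | CC1(C)OC1CC/C(C)=C/CC/C(C)=C/CO | intermediate
8 | (4E,8E)-10-hydroxy-4,8-dimethyldeca-4,8-dienal | O=CCC/C(C)=C/CC/C(C)=C/CO | intermediate
9 | allyl (2E,6E,10E)-12-hydroxy-6,10-dimethyl-2-(4-methylpent-3-en-1-yl)dodeca-2,6,10-trienoate | C=CCOC(=O)/C(CCC=C(C)C)=C/CC/C(C)=C/CC/C(C)=C/CO | intermediate
10 | 2,3-dimethylbenzene-1,4-diol | Cc1c(O)ccc(O)c1C | starting material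
11 | allyl (2E,6E,10E)-12-(2,5-dihydroxy-3,4-dimethylphenyl)-6,10-dimethyl-2-(4-methylpent-3-en-1-yl)dodeca-2,6,10-trienoate | C=CCOC(=O)/C(CCC=C(C)C)=C/CC/C(C)=C/CC/C(C)=C/Cc1cc(O)c(C)c(C)c1O | intermediate
12 | allyl (2E,6E,10E)-12-(4,5-dimethyl-3,6-dioxocyclohexa-1,4-dien-1-yl)-6,10-dimethyl-2-(4-methylpent-3-en-1-yl)dodeca-2,6,10-trienoate | C=CCOC(=O)/C(CCC=C(C)C)=C/CC/C(C)=C/CC/C(C)=C/CC1=CC(=O)C(C)=C(C)C1=O | intermediate
13 | allyl (2E,6E,10E)-12-[(Z)-3-hydroxy-4,5-dimethyl-6-oxocyclohexa-2,4-dien-1-ylidene]-6,10-dimethyl-2-(4-methylpent-3-en-1-yl)dodeca-2,6,10-trienoate | C=CCOC(=O)/C(CCC=C(C)C)=C/CC/C(C)=C/CC/C(C)=C/C=C1/C=C(O)C(C)=C(C)C1=O | intermediate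
14 | allyl (2E,6E)-9-[(2S)-6-hydroxy-2,7,8-trimethyl-2H-chromen-2-yl]-6-methyl-2-(4-methylpent-3-en-1-yl)nona-2,6-dienoate | CC(C)=CCC/C(=C\CC/C(C)=C/CC[C@@]1(C)C=Cc2cc(O)c(C)c(C)c2O1)C(=O)OCC=C | intermediate
15 | (2E,6E)-9-[(2S)-6-hydroxy-2,7,8-trimethyl-2H-chromen-2-yl]-6-methyl-2-(4-methylpent-3-en-1-yl)nona-2,6-dienoic acid | CC(C)=CCC/C(=C\CC/C(C)=C/CC[C@@]1(C)C=Cc2cc(O)c(C)c(C)c2O1)C(=O)O | target

**Step count and risk**

Total steps: 7. Longest linear sequence: 6 steps (5 → 7 → 8 → 9 → 12 → 14 → 15); step 1 is the side branch.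

Steps most likely to fail:

Step 6 is the highest risk. It is an untested enantioselective method: catalyst turnover, racemic closure of 13 when it is not bound to the catalyst, and the sense of induction are all unknown. The fallback sets out from 12. The known isomerisation is run without chiral control (pyridine, 90 °C, dark) to give the racemic chromenol allyl ester F1. This is resolved by preparative HPLC on an amylose tris(3,5-dimethylphenylcarbamate) phase, and the (2S)-enantiomer is 14, where the route is rejoined.

Step 5 is the second risk. It is a low-yielding Friedel–Crafts reaction on the most advanced fragment, with competing cation–olefin cyclisation, chroman formation and partial loss of the 10E geometry that step 6 relays into C2. The fallback sets out from 9. PBr3 (Et2O, 0 °C) gives the allylic bromide F2. Separately, commercial 1,4-dimethoxy-2,3-dimethylbenzene is ortho-lithiated (n-BuLi, TMEDA, Et2O, 0 → 20 °C) to (2,5-dimethoxy-3,4-dimethylphenyl)lithium F3 and transmetallated with CuBr·SMe2 to the arylcopper F4 (monovalent copper). This reagent (1.2 equiv, THF, −40 → 0 °C) displaces the bromide of F2 at the primary carbon without touching the alkene geometry or the esters, giving the dimethoxyarene F5. Oxidative demethylation with (NH4)2Ce(NO3)6 (MeCN/H2O, 0 °C) comes back to the route at 12.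

Step 1 is the third risk, because SN2 attack of a stabilised ylide on an unactivated primary bromide may be sluggish. The fallback sets out from 2. Commercial allyl diethylphosphonoacetate is deprotonated (NaH, DMSO, 20 → 60 °C) and alkylated with 2 to give the phosphonate F6. This is condensed directly with aldehyde 8 in a Horner–Wadsworth–Emmons reaction (MeMgBr, THF, reflux; magnesium phosphonoenolates give high E ratios with α-branched phosphonoacetates, and the minor 2Z ester is removed by chromatography). The route is rejoined at 9, bypassing 4.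

**Further compounds**

F1 | step 6 | racemic allyl (2E,6E)-9-(6-hydroxy-2,7,8-trimethyl-2H-chromen-2-yl)-6-methyl-2-(4-methylpent-3-en-1-yl)nona-2,6-dienoate | CC(C)=CCC/C(=C\CC/C(C)=C/CCC1(C)C=Cc2cc(O)c(C)c(C)c2O1)C(=O)OCC=C
F2 | step 5 | allyl (2E,6E,10E)-12-bromo-6,10-dimethyl-2-(4-methylpent-3-en-1-yl)dodeca-2,6,10-trienoate | C=CCOC(=O)/C(CCC=C(C)C)=C/CC/C(C)=C/CC/C(C)=C/CBr
F3 | step 5 | (2,5-dimethoxy-3,4-dimethylphenyl)lithium | [Li]c1cc(OC)c(C)c(C)c1OC
F4 | step 5 | (2,5-dimethoxy-3,4-dimethylphenyl)copper | [Cu]c1cc(OC)c(C)c(C)c1OC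
F5 | step 5 | allyl (2E,6E,10E)-12-(2,5-dimethoxy-3,4-dimethylphenyl)-6,10-dimethyl-2-(4-methylpent-3-en-1-yl)dodeca-2,6,10-trienoate | C=CCOC(=O)/C(CCC=C(C)C)=C/CC/C(C)=C/CC/C(C)=C/Cc1cc(OC)c(C)c(C)c1OC
F6 | step 1 | allyl 2-(diethoxyphosphoryl)-6-methylhept-5-enoate (racemic) | C=CCOC(=O)C(CCC=C(C)C)P(=O)(OCC)OCC
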